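**Plan**
Numbering: ring A = C1–C5 and C10, ring B = C5–C10, C17 = exocyclic CH2 on C8, C11 = CH2 between C9 and pyrone C3' (the ring carbon between C2'–OMe and C4'=O). β is the face of the C3 hydroxyl: 3-OH, the C4 side chain and C11 are β, while H5, H9, 4-CH3 and 10-CH3 are α, so the target is a cis-fused decalin (3S,4R,5R,9S,10S).
Cuts: C8–C9 of ring B (last C–C bond), then C11–C3' (made at the alkene level as an sp2–sp2 bond), C4–CH3, the two Diels–Alder bonds C1–C2 and C5–C10 of ring A, and C4=C5 of an acyclic enone.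
Enabling feature: the array C17H2=C8–C9(H)–C11H2–C3'(pyrone) is the footprint of a reductive 1,7-enyne closure. A terminal alkyne C8≡C17 becomes the exocyclic methylene, and the γ-pyrone ring on C11 makes C9=C11 a styrene-like acceptor that takes a C8 vinyl radical only at C9.
Forward: HWE enone, 2-silyloxydiene, Diels–Alder with methacrolein (ring A), Takai iodo-olefination, C4 methylation, side-chain hydration with C3 reduction, protection and formylation, Negishi union with an iodopyrone made in three steps, radical closure of ring B, desilylation.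
Stereochemistry: C5 and C10 come from the catalytic enantioselective endo Diels–Alder step. C4 (methylation), C3 (hydride) and C9 (ring closure) follow by substrate control from these two centres.

Key step: step 16

Assumption: the (R)-configured oxazaborolidinium catalyst is taken to deliver the (1R,2S) adduct 9; should the sense of induction be the opposite, the (S)-configured catalyst is used and nothing else changes.

Step 1
Reactants: 1 dimethyl (2-oxopropyl)phosphonate; 2 1-bromo-3-methylbut-2-ene (prenyl bromide)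
Product: 3 dimethyl (6-methyl-2-oxohept-5-en-3-yl)phosphonate (racemic)
Conditions: NaH, THF, 0 → 23 °C
Reagents that add atoms: none
Why: SN2 C-alkylation of the doubly stabilised β-ketophosphonate carbanion by a reactive allylic bromide gives the α-prenyl phosphonate, whose stereocentre does not matter because it becomes sp2 in step 3.

Step 2
Reactants: 4 pent-4-yn-1-ol
Product: 5 pent-4-ynal
Conditions: TEMPO (10 mol %), PhI(OAc)2, CH2Cl2, 23 °C
Reagents that add atoms: none
Why: Oxoammonium-mediated oxidation of a primary alcohol stops at the aldehyde and does not touch the terminal alkyne.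

Step 3
Reactants: 3 dimethyl (6-methyl-2-oxohept-5-en-3-yl)phosphonate; 5 pent-4-ynal
Product: 6 (E)-3-(3-methylbut-2-enyl)oct-3-en-7-yn-2-one
Conditions: NaH, THF, 0 °C; then 5, 0 → 23 °C
Reagents that add atoms: none
Why: Horner–Wadsworth–Emmons olefination of an unhindered aldehyde with an α-branched β-ketophosphonate gives the trisubstituted enone, and the reversible addition favours the E isomer with the C6 chain trans to the acetyl group, as the diene of step 5 requires.

Step 4
Reactants: 6 (E)-3-(3-methylbut-2-enyl)oct-3-en-7-yn-2-one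
Product: 7 (E)-triisopropyl{[3-(3-methylbut-2-enyl)octa-1,3-dien-7-yn-2-yl]oxy}silane
Conditions: TIPSOTf, Et3N, CH2Cl2, 0 °C
Reagents that add atoms: triisopropylsilyl trifluoromethanesulfonate, CC(C)[Si](C(C)C)(C(C)C)OS(=O)(=O)C(F)(F)F
Why: Soft enolisation with a silyl triflate and a tertiary amine removes a proton from the acetyl CH3 and gives the cross-conjugated 2-silyloxy-1,3-diene with the C4=C5 geometry intact, the terminal alkyne not being acidic enough to react.

Step 5
Reactants: 7 (E)-triisopropyl{[3-(3-methylbut-2-enyl)octa-1,3-dien-7-yn-2-yl]oxy}silane; 8 methacrolein (2-methylprop-2-enal)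
Product: 9 (1R,2S)-2-(but-3-ynyl)-1-methyl-3-(3-methylbut-2-enyl)-4-(triisopropylsilyloxy)cyclohex-3-ene-1-carbaldehyde (butynyl chain cis to CHO)
Conditions: (R)-3,3-diphenyl-1-(o-tolyl)tetrahydro-1H,3H-pyrrolo[1,2-c][1,3,2]oxazaborole (20 mol %), HNTf2 (18 mol %), CH2Cl2, −78 → −40 °C
Reagents that add atoms: none
Why: In this enantioselective Diels–Alder reaction the 2-silyloxy group ("para") and the terminal alkyl group ("ortho") both direct C5 to the methyl-bearing carbon of the activated enal, the endo transition state (formyl under the diene) puts the outside C6 chain cis to the formyl carbon C9, and the chiral oxazaborolidinium ion shields one enal face and so fixes the absolute configuration of C5 and C10.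

Step 6
Reactants: 9 (1R,2S)-2-(but-3-ynyl)-1-methyl-3-(3-methylbut-2-enyl)-4-(triisopropylsilyloxy)cyclohex-3-ene-1-carbaldehyde
Product: 10 {[(3R,4R)-3-(but-3-ynyl)-4-[(E)-2-iodoethenyl]-4-methyl-2-(3-methylbut-2-enyl)cyclohex-1-en-1-yl]oxy}triisopropylsilane
Conditions: CrCl2 (6 equiv), CHI3 (2 equiv), THF, 0 → 23 °C
Reagents that add atoms: iodoform, IC(I)I
Why: Takai olefination with the gem-dichromium species from CHI3 and CrCl2 converts even α-quaternary aldehydes into E-iodoalkenes under non-basic conditions that leave the silyl enol ether, the alkyne and both stereocentres untouched.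

Step 7
Reactants: 10 {[(3R,4R)-3-(but-3-ynyl)-4-[(E)-2-iodoethenyl]-4-methyl-2-(3-methylbut-2-enyl)cyclohex-1-en-1-yl]oxy}triisopropylsilane
Product: 12 (2R,3R,4R)-3-(but-3-ynyl)-4-[(E)-2-iodoethenyl]-2,4-dimethyl-2-(3-methylbut-2-enyl)cyclohexan-1-one, via tetrabutylammonium enolate 11 (not isolated)
Conditions: MeI (10 equiv), Bu4NF (1.1 equiv, anhydrous), 4 Å MS, THF, −78 → 0 °C
Reagents that add atoms: iodomethane, CI
Why: Fluoride cleavage of the regiodefined silyl enol ether releases the C3–C4 enolate, and its C-methylation (regiospecific enolate alkylation) should occur on the α face, opposite to the adjacent C5 butynyl chain (pseudo-axial to avoid allylic strain with the prenyl group) and to the C10 iodovinyl group, so that 4-CH3 is α and the prenyl group β.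

Step 8
Reactants: 12 (2R,3R,4R)-3-(but-3-ynyl)-4-[(E)-2-iodoethenyl]-2,4-dimethyl-2-(3-methylbut-2-enyl)cyclohexan-1-one
Product: 13 (2R,3R,4R)-3-(but-3-ynyl)-2-[(3,3-dimethyloxiran-2-yl)methyl]-4-[(E)-2-iodoethenyl]-2,4-dimethylcyclohexan-1-one (both oxirane epimers)
Conditions: mCPBA (1.05 equiv), CH2Cl2, 0 °C
Reagents that add atoms: 3-chloroperoxybenzoic acid, OOC(=O)c1cccc(Cl)c1
Why: Prilezhaev epoxidation follows alkene nucleophilicity, so the trisubstituted prenyl double bond reacts far faster than the iodoalkene, the alkyne or the hindered ketone, and the uncontrolled oxirane stereocentre disappears in step 9.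

Step 9
Reactants: 13 (2R,3R,4R)-3-(but-3-ynyl)-2-[(3,3-dimethyloxiran-2-yl)methyl]-4-[(E)-2-iodoethenyl]-2,4-dimethylcyclohexan-1-one
Product: 14 (1S,2R,3R,4R)-3-(but-3-ynyl)-2-(3-hydroxy-3-methylbutyl)-4-[(E)-2-iodoethenyl]-2,4-dimethylcyclohexan-1-ol
Conditions: LiEt3BH (3.5 equiv), THF, −78 → 0 °C; H2O
Reagents that add atoms: none
Why: The hydride opens the trisubstituted oxirane by SN2 attack at its CH carbon to give the tertiary alcohol and reduces the ketone from the α face, since the β face is screened in either chair by the C4 side chain and the C5 and C10 substituents, which sets 3β-OH (3S) while the sp2 C–I bond stays inert.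

Step 10
Reactants: 14 (1S,2R,3R,4R)-3-(but-3-ynyl)-2-(3-hydroxy-3-methylbutyl)-4-[(E)-2-iodoethenyl]-2,4-dimethylcyclohexan-1-ol
Product: 15 4-{(1R,2R,3R,6S)-2-(but-3-ynyl)-3-[(E)-2-iodoethenyl]-1,3-dimethyl-6-(triethylsilyloxy)cyclohexyl}-2-methylbutan-2-ol
Conditions: TESCl (1.1 equiv), imidazole, DMF, 0 → 23 °C
Reagents that add atoms: chlorotriethylsilane, CC[Si](Cl)(CC)CC
Why: Silylation with a chlorosilane and imidazole discriminates kinetically between the secondary C3 hydroxyl and the tertiary carbinol, which does not react under these conditions.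

Step 11
Reactants: 15 4-{(1R,2R,3R,6S)-2-(but-3-ynyl)-3-[(E)-2-iodoethenyl]-1,3-dimethyl-6-(triethylsilyloxy)cyclohexyl}-2-methylbutan-2-ol
Product: 16 4-{(1R,2R,3R,6S)-2-(but-3-ynyl)-3-[(E)-2-iodoethenyl]-1,3-dimethyl-6-(triethylsilyloxy)cyclohexyl}-2-methylbutan-2-yl formate
Conditions: preformed acetic formic anhydride, pyridine, DMAP (cat.), CH2Cl2, 0 → 23 °C
Reagents that add atoms: acetic formic anhydride, CC(=O)OC=O
Why: DMAP-catalysed acyl transfer from the mixed anhydride occurs at its smaller and more electrophilic formyl carbon, which allows O-formylation of the tertiary alcohol without touching the silyl ether.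

Step 12
Reactants: 17 methyl acetoacetate; 18 malonyl dichloride
Product: 19 methyl 4-hydroxy-2-methyl-6-oxo-6H-pyran-3-carboxylate
Conditions: CH2Cl2, 0 → 40 °C
Reagents that add atoms: none
Why: Malonyl dichloride acylates the β-keto ester once at its α-carbon and once at its enol oxygen (C,O-bisacylation, a standard 4-hydroxy-2-pyrone synthesis), which closes the ring with ester and methyl group on adjacent ring carbons.

Step 13
Reactants: 19 methyl 4-hydroxy-2-methyl-6-oxo-6H-pyran-3-carboxylate
Product: 20 methyl 6-methoxy-2-methyl-4-oxo-4H-pyran-3-carboxylate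
Conditions: MeOTf, CH2Cl2, 23 °C
Reagents that add atoms: methyl trifluoromethanesulfonate, COS(=O)(=O)C(F)(F)F
Why: The hard methylating agent attacks the most basic site of the neutral 4-hydroxy-2-pyrone, the lactone carbonyl oxygen (the 4-OH is hydrogen-bonded to the ester), and proton loss from the 2-methoxy-4-hydroxypyrylium ion gives the 2-methoxy-4-pyrone (known α-pyrone to γ-pyrone O-methylation).

Step 14
Reactants: 20 methyl 6-methoxy-2-methyl-4-oxo-4H-pyran-3-carboxylate
Product: 21 methyl 5-iodo-6-methoxy-2-methyl-4-oxo-4H-pyran-3-carboxylate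
Conditions: NIS, CF3CO2H (cat.), MeCN, 23 °C
Reagents that add atoms: N-iodosuccinimide, O=C1CCC(=O)N1I
Why: Electrophilic iodination takes place at the only ring CH (C3'), which is the nucleophilic β-carbon of the C2'(OMe)=C3' enol-ether unit.

Step 15
Reactants: 21 methyl 5-iodo-6-methoxy-2-methyl-4-oxo-4H-pyran-3-carboxylate; 16 4-{(1R,2R,3R,6S)-2-(but-3-ynyl)-3-[(E)-2-iodoethenyl]-1,3-dimethyl-6-(triethylsilyloxy)cyclohexyl}-2-methylbutan-2-yl formate
Product: 23 methyl 5-[(E)-2-{(1S,2R,3R,4S)-2-(but-3-ynyl)-3-[3-(formyloxy)-3-methylbutyl]-1,3-dimethyl-4-(triethylsilyloxy)cyclohexyl}ethenyl]-6-methoxy-2-methyl-4-oxo-4H-pyran-3-carboxylate, via pyronylzinc iodide 22 (not isolated)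
Conditions: 21, Zn dust, LiCl, THF, 23 °C; then 16, Pd2(dba)3 (2.5 mol %), SPhos (10 mol %), THF, 23 → 40 °C
Reagents that add atoms: none
Why: In this Negishi coupling the LiCl-assisted zinc insertion tolerates ester and pyrone, and the organozinc couples with the E-iodoalkene with retention of geometry under neutral conditions that spare formate, silyl ether and terminal alkyne.

Step 16
Reactants: 23 methyl 5-[(E)-2-{(1S,2R,3R,4S)-2-(but-3-ynyl)-3-[3-(formyloxy)-3-methylbutyl]-1,3-dimethyl-4-(triethylsilyloxy)cyclohexyl}ethenyl]-6-methoxy-2-methyl-4-oxo-4H-pyran-3-carboxylate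
Product: 25 methyl 5-{[(1S,4aR,5R,6S,8aS)-5-[3-(formyloxy)-3-methylbutyl]-5,8a-dimethyl-2-methylidene-6-(triethylsilyloxy)decahydronaphthalen-1-yl]methyl}-6-methoxy-2-methyl-4-oxo-4H-pyran-3-carboxylate, via exocyclic vinylstannane 24 (not isolated)
Conditions: Bu3SnH (1.5 equiv) and AIBN (0.2 equiv) added over 6 h, PhH (0.01 M), 80 °C; then AcOH, CH2Cl2, 23 °C
Reagents that add atoms: none
Why: Bu3Sn• adds reversibly to the terminal alkyne carbon C17, the σ-vinyl radical so formed at C8 attacks C9 of the alkenylpyrone, the C11 radical (delocalised into the C3'=C2' enol-ether unit of the pyrone ring) takes hydrogen from Bu3SnH to carry the chain, and AcOH then protonates vinylstannane 24 at C17, where the β-tin effect stabilises the tertiary C8 cation, so that tin leaves and C8=C17H2 appears without migration of the double bond. The closest known reaction type is the stannyl-radical-induced cyclisation of enynes (vinyl radical cyclisation) followed by protodestannylation. Ring B closes in the 6-exo-trig mode, and the 7-endo alternative (attack at C11) would give an unstabilised secondary radical at C9 and should not compete. The new stereocentre C9 is controlled by ring A: in the chair-like transition state the fully substituted C4 must be equatorial on the forming ring (C1 axial, 10-CH3 equatorial), because in the other chair the first CH2 of the C4 side chain would be syn-pentane to both C7 and C9, and the C9=C11 bond lies pseudo-equatorial, which places H9 cis to H5 and C11 on the β face (9S). The step needs chemoselective radical generation and ring closure faster than hydrogen transfer: tin-radical addition to the alkene is reversible and unproductive, C4 and C10 carry no hydrogen so that no 1,5-hydrogen shift to C8 is possible, the pyrone-activated acceptor accelerates closure, and slow addition keeps the stannane concentration low.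

Step 17
Reactants: 25 methyl 5-{[(1S,4aR,5R,6S,8aS)-5-[3-(formyloxy)-3-methylbutyl]-5,8a-dimethyl-2-methylidene-6-(triethylsilyloxy)decahydronaphthalen-1-yl]methyl}-6-methoxy-2-methyl-4-oxo-4H-pyran-3-carboxylate
Product: 26 methyl 5-{[(1S,4aR,5R,6S,8aS)-5-[3-(formyloxy)-3-methylbutyl]-6-hydroxy-5,8a-dimethyl-2-methylidenedecahydronaphthalen-1-yl]methyl}-6-methoxy-2-methyl-4-oxo-4H-pyran-3-carboxylate (CNP0292250.1)
Conditions: HF·pyridine, pyridine, THF, 0 → 23 °C
Reagents that add atoms: none
Why: Buffered fluoride cleaves the Si–O bond of the triethylsilyl ether selectively, and the mild non-nucleophilic medium leaves the tertiary formate, the methyl ester, the methoxypyrone and the exocyclic methylene unchanged.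

**Compound list**
1 | dimethyl (2-oxopropyl)phosphonate | CC(=O)CP(=O)(OC)OC | starting material
2 | 1-bromo-3-methylbut-2-ene (prenyl bromide) | CC(C)=CCBr | starting material
3 | dimethyl (6-methyl-2-oxohept-5-en-3-yl)phosphonate (racemic) | CC(=O)C(CC=C(C)C)P(=O)(OC)OC | intermediate
4 | pent-4-yn-1-ol | C#CCCCO | starting material
5 | pent-4-ynal | C#CCCC=O | intermediate
6 | (E)-3-(3-methylbut-2-enyl)oct-3-en-7-yn-2-one | CC(=O)/C(CC=C(C)C)=C/CCC#C | intermediate
7 | (E)-triisopropyl{[3-(3-methylbut-2-enyl)octa-1,3-dien-7-yn-2-yl]oxy}silane | C=C(O[Si](C(C)C)(C(C)C)C(C)C)/C(CC=C(C)C)=C/CCC#C | intermediate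
8 | methacrolein (2-methylprop-2-enal) | C=C(C)C=O | starting material
9 | (1R,2S)-2-(but-3-ynyl)-1-methyl-3-(3-methylbut-2-enyl)-4-(triisopropylsilyloxy)cyclohex-3-ene-1-carbaldehyde | C#CCC[C@H]1C(CC=C(C)C)=C(O[Si](C(C)C)(C(C)C)C(C)C)CC[C@@]1(C)C=O | intermediate
10 | {[(3R,4R)-3-(but-3-ynyl)-4-[(E)-2-iodoethenyl]-4-methyl-2-(3-methylbut-2-enyl)cyclohex-1-en-1-yl]oxy}triisopropylsilane | C#CCC[C@H]1C(CC=C(C)C)=C(O[Si](C(C)C)(C(C)C)C(C)C)CC[C@@]1(C)/C=C/I | intermediate
11 | tetrabutylammonium (3R,4R)-3-(but-3-ynyl)-4-[(E)-2-iodoethenyl]-4-methyl-2-(3-methylbut-2-enyl)cyclohex-1-en-1-olate | C#CCC[C@H]1C(CC=C(C)C)=C([O-])CC[C@@]1(C)/C=C/I.CCCC[N+](CCCC)(CCCC)CCCC | intermediate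
12 | (2R,3R,4R)-3-(but-3-ynyl)-4-[(E)-2-iodoethenyl]-2,4-dimethyl-2-(3-methylbut-2-enyl)cyclohexan-1-one | C#CCC[C@H]1[C@@](C)(CC=C(C)C)C(=O)CC[C@@]1(C)/C=C/I | intermediate
13 | (2R,3R,4R)-3-(but-3-ynyl)-2-[(3,3-dimethyloxiran-2-yl)methyl]-4-[(E)-2-iodoethenyl]-2,4-dimethylcyclohexan-1-one (both oxirane epimers) | C#CCC[C@H]1[C@@](C)(CC2OC2(C)C)C(=O)CC[C@@]1(C)/C=C/I | intermediate
14 | (1S,2R,3R,4R)-3-(but-3-ynyl)-2-(3-hydroxy-3-methylbutyl)-4-[(E)-2-iodoethenyl]-2,4-dimethylcyclohexan-1-ol | C#CCC[C@H]1[C@@](C)(CCC(C)(C)O)[C@@H](O)CC[C@@]1(C)/C=C/I | intermediate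
15 | 4-{(1R,2R,3R,6S)-2-(but-3-ynyl)-3-[(E)-2-iodoethenyl]-1,3-dimethyl-6-(triethylsilyloxy)cyclohexyl}-2-methylbutan-2-ol | C#CCC[C@H]1[C@@](C)(CCC(C)(C)O)[C@@H](O[Si](CC)(CC)CC)CC[C@@]1(C)/C=C/I | intermediate
16 | 4-{(1R,2R,3R,6S)-2-(but-3-ynyl)-3-[(E)-2-iodoethenyl]-1,3-dimethyl-6-(triethylsilyloxy)cyclohexyl}-2-methylbutan-2-yl formate | C#CCC[C@H]1[C@@](C)(CCC(C)(C)OC=O)[C@@H](O[Si](CC)(CC)CC)CC[C@@]1(C)/C=C/I | intermediate
17 | methyl acetoacetate | CC(=O)CC(=O)OC | starting material
18 | malonyl dichloride | O=C(Cl)CC(=O)Cl | starting material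
19 | methyl 4-hydroxy-2-methyl-6-oxo-6H-pyran-3-carboxylate | COC(=O)C1=C(C)OC(=O)C=C1O | intermediate
20 | methyl 6-methoxy-2-methyl-4-oxo-4H-pyran-3-carboxylate | COC(=O)c1c(C)oc(OC)cc1=O | intermediate
21 | methyl 5-iodo-6-methoxy-2-methyl-4-oxo-4H-pyran-3-carboxylate | COC(=O)c1c(C)oc(OC)c(I)c1=O | intermediate
22 | [5-(methoxycarbonyl)-2-methoxy-6-methyl-4-oxo-4H-pyran-3-yl]zinc iodide | COC(=O)c1c(C)oc(OC)c([Zn]I)c1=O | intermediate
23 | methyl 5-[(E)-2-{(1S,2R,3R,4S)-2-(but-3-ynyl)-3-[3-(formyloxy)-3-methylbutyl]-1,3-dimethyl-4-(triethylsilyloxy)cyclohexyl}ethenyl]-6-methoxy-2-methyl-4-oxo-4H-pyran-3-carboxylate | C#CCC[C@H]1[C@@](C)(CCC(C)(C)OC=O)[C@@H](O[Si](CC)(CC)CC)CC[C@@]1(C)/C=C/c2c(OC)oc(C)c(C(=O)OC)c2=O | intermediate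
24 | C17-tributylstannyl derivative of 25 (exocyclic vinylstannane, E/Z mixture) | CCCC[Sn](CCCC)(CCCC)C=C1CC[C@H]2[C@@](C)(CCC(C)(C)OC=O)[C@@H](O[Si](CC)(CC)CC)CC[C@@]2(C)[C@H]1Cc3c(OC)oc(C)c(C(=O)OC)c3=O | intermediate
25 | methyl 5-{[(1S,4aR,5R,6S,8aS)-5-[3-(formyloxy)-3-methylbutyl]-5,8a-dimethyl-2-methylidene-6-(triethylsilyloxy)decahydronaphthalen-1-yl]methyl}-6-methoxy-2-methyl-4-oxo-4H-pyran-3-carboxylate | C=C1CC[C@H]2[C@@](C)(CCC(C)(C)OC=O)[C@@H](O[Si](CC)(CC)CC)CC[C@@]2(C)[C@H]1Cc3c(OC)oc(C)c(C(=O)OC)c3=O | intermediate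
26 | methyl 5-{[(1S,4aR,5R,6S,8aS)-5-[3-(formyloxy)-3-methylbutyl]-6-hydroxy-5,8a-dimethyl-2-methylidenedecahydronaphthalen-1-yl]methyl}-6-methoxy-2-methyl-4-oxo-4H-pyran-3-carboxylate (CNP0292250.1) | C=C1CC[C@H]2[C@@](C)(CCC(C)(C)OC=O)[C@@H](O)CC[C@@]2(C)[C@H]1Cc1c(OC)oc(C)c(C(=O)OC)c1=O | target

Total step count: 17. Longest linear sequence: 13 steps (steps 1, 3–11, 15–17).

**Steps most likely to fail**

Step 16. Hydrogen transfer to the C8 vinyl radical may outrun ring closure (plain hydrostannation of the alkyne), or the preference for the chair with C4 equatorial may be too small. The fallback sets out from 23 and returns at 25. It replaces the radical chain by a palladium-hydride reductive enyne cyclisation (Pd2(dba)3·CHCl3, P(o-tol)3, AcOH, Et3SiH, toluene, 23 °C). Hydropalladation of the alkyne places divalent palladium on C8, a syn 6-exo carbopalladation of C9=C11 follows through an ordered, alkene-bound transition state, and the pyrone-stabilised C11–Pd bond is cleaved by the silane. No compound outside the list is formed (F0).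

Step 5. The hindered 1,2,3-trisubstituted diene may show low reactivity, the endo preference may erode, or the enantiofacial control by the catalyst may be insufficient. The fallback sets out from 7 and 8 and returns at 9, giving up asymmetric catalysis in favour of a racemic cycloaddition and resolution.
- MeAlCl2 (20 mol %, CH2Cl2, −78 °C) gives the endo adduct as the racemate, that is 9 together with its mirror image ent-9 F1.
- Condensation with (1R,2R)-N,N'-dimethyl-1,2-diphenylethane-1,2-diamine (4 Å MS, Et2O, 23 °C) gives two diastereomeric aminals, the imidazolidine of 9 F2 and the imidazolidine of ent-9 F3, which are separated by chromatography.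
- Mild hydrolysis of F2 (aqueous citric acid/Et2O, 0 °C) returns enantiopure 9 and the recoverable diamine.

Step 15. The metalated pyrone may open by β-elimination, or transmetalation of the doubly ortho-substituted organozinc may be slow, leading to protodemetalation. The fallback sets out from 21 and 16 and returns at 23, using an isolable tin nucleophile instead of the organozinc made in the flask.
- 21 with Bu3SnSnBu3 and Pd(PPh3)4 (toluene, 100 °C) gives methyl 6-methoxy-2-methyl-4-oxo-5-(tributylstannyl)-4H-pyran-3-carboxylate F4.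
- F4 is purified and then joined to 16 by a copper-assisted Stille coupling (Pd2(dba)3, AsPh3, CuI cat., DMF, 23 → 40 °C).

**Further compounds**
F1 | step 5 | (1S,2R)-2-(but-3-ynyl)-1-methyl-3-(3-methylbut-2-enyl)-4-(triisopropylsilyloxy)cyclohex-3-ene-1-carbaldehyde (ent-9) | C#CCC[C@@H]1C(CC=C(C)C)=C(O[Si](C(C)C)(C(C)C)C(C)C)CC[C@]1(C)C=O
F2 | step 5 | (4R,5R)-1,3-dimethyl-4,5-diphenylimidazolidine bearing the cyclohexenyl residue of 9 at C2 | C#CCC[C@H]1C(CC=C(C)C)=C(O[Si](C(C)C)(C(C)C)C(C)C)CC[C@@]1(C)C2N(C)[C@H](c3ccccc3)[C@@H](c3ccccc3)N2C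
F3 | step 5 | (4R,5R)-1,3-dimethyl-4,5-diphenylimidazolidine bearing the cyclohexenyl residue of ent-9 at C2 | C#CCC[C@@H]1C(CC=C(C)C)=C(O[Si](C(C)C)(C(C)C)C(C)C)CC[C@]1(C)C2N(C)[C@H](c3ccccc3)[C@@H](c3ccccc3)N2C
F4 | step 15 | methyl 6-methoxy-2-methyl-4-oxo-5-(tributylstannyl)-4H-pyran-3-carboxylate | COC(=O)c1c(C)oc(OC)c([Sn](CCCC)(CCCC)CCCC)c1=O
F0 | step 16 | none | none
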